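The route rests on disconnecting the dimethylpyran ring fused to ring B at both ends of its isobutenyl unit: the CH=CH bond next to C3' and the O4'–CMe2 bond. Both form in one operation when a ring B salicylaldehyde (formyl on C3', free OH on C4', prenyl already on C2', O5' capped as MOM, a second formyl on C1') meets 2-methylprop-1-enylboronic acid and catalytic dibenzylamine: Petasis alkenyl transfer, amine loss to an ortho-quinone methide and oxa-6π electrocyclisation. The step exploits the ortho relation of the C3' formyl and O4'. The C1' formyl, para to O4', survives and then builds ring C by Claisen–Schmidt/Algar–Flynn–Oyamada chemistry.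

Key step: step 4

Assumption: flavonoid numbering is used (ring A C5–C8, ring C the pyranone, ring B C1'–C6'); the target has no stereocentre, so the only geometric element set on the way is the E double bond of the transient chalcone.

Step 1
Reactants: 1 2-bromo-4,5-dihydroxybenzaldehyde
Product: 2 2-bromo-4-hydroxy-5-(methoxymethoxy)benzaldehyde
Conditions: NaH (2.2 equiv), DMF, 0 °C; MOMCl (1.0 equiv), 0 °C to rt; aq. NH4Cl
Reagents that add atoms: chloromethyl methyl ether, COCCl
Why: In the catechol dianion the 5-phenoxide, not conjugated to the para-formyl group, is the more nucleophilic oxygen and should take the single equivalent of electrophile (regioselective Williamson-type O-alkylation).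

Step 2
Reactants: 2 2-bromo-4-hydroxy-5-(methoxymethoxy)benzaldehyde; 3 tributyl(3-methylbut-2-enyl)stannane
Product: 4 4-hydroxy-5-(methoxymethoxy)-2-(3-methylbut-2-enyl)benzaldehyde
Conditions: Pd(PPh3)4 (5 mol%), DMF, 95 °C
Reagents that add atoms: none
Why: Migita–Kosugi–Stille coupling of an ortho-formyl aryl bromide with an allylic stannane, in which reductive elimination at the less hindered allyl terminus should give the linear prenyl group and the free phenol is tolerated.

Step 3
Reactants: 4 4-hydroxy-5-(methoxymethoxy)-2-(3-methylbut-2-enyl)benzaldehyde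
Product: 5 4-hydroxy-5-(methoxymethoxy)-2-(3-methylbut-2-enyl)benzene-1,3-dicarbaldehyde
Conditions: MgCl2, Et3N, (CH2O)n, MeCN, reflux; cold aq. citric acid
Reagents that add atoms: paraformaldehyde (as formaldehyde), C=O
Why: Casnati–Skattebøl ortho-formylation, in which the magnesium phenoxide delivers formaldehyde to C3', the only free carbon ortho to O4' (the other carries the MOM ether), and a second formaldehyde oxidises the hydroxymethyl intermediate by hydride transfer.

Step 4
Reactants: 5 4-hydroxy-5-(methoxymethoxy)-2-(3-methylbut-2-enyl)benzene-1,3-dicarbaldehyde; 6 (2-methylprop-1-enyl)boronic acid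
Product: 9 8-(methoxymethoxy)-2,2-dimethyl-5-(3-methylbut-2-enyl)-2H-chromene-6-carbaldehyde, via Petasis allylic amine 7 (not isolated), via ortho-quinone methide 8 (not isolated)
Conditions: 6 (1.5 equiv), Bn2NH (30 mol%), 1,4-dioxane, 90 °C
Reagents that add atoms: none
Why: Dibenzylamine condenses with the C3' formyl group to an iminium ion while the adjacent O4' phenol binds the boronic acid as a tetracoordinate boronate, which transfers the 2-methylprop-1-enyl group intramolecularly to the iminium carbon (Petasis borono-Mannich step, new C–C bond) to give allylic amine 7. On heating, 7 expels dibenzylamine with phenol assistance to form ortho-quinone methide 8, whose thermal disrotatory oxa-6π electrocyclisation (formally a 6-endo closure of O4' onto the CMe2 terminus) forms the O–C bond and the 2H-pyran ring and returns the amine to the cycle. The closest known reaction type is the amine-catalysed Petasis synthesis of 2H-chromenes from salicylaldehydes and alkenylboronic acids. No stereocentre is created, since the pyran C2 carries two methyl groups and the former formyl carbon ends as an sp2 centre. The step needs chemoselectivity between the two formyl groups and a phenol that is free to bind boron: only the C3' formyl has an ortho hydroxyl to deliver the alkenyl group, the C1' formyl is para to O4' and cannot take part, and O5' is capped as the MOM ether so no catechol boronate can sequester the reagent.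

Step 5
Reactants: 10 1-(2,4,6-trihydroxyphenyl)ethanone; 11 1-bromo-3-methylbut-2-ene
Product: 12 1-[2,6-dihydroxy-4-(3-methylbut-2-enyloxy)phenyl]ethanone
Conditions: 11 (1.0 equiv), K2CO3 (1.1 equiv), acetone, rt to 50 °C
Reagents that add atoms: none
Why: The 4-OH is the only hydroxyl not hydrogen-bonded to the acetyl group and the most acidic, so one equivalent of the bromide under carbonate conditions should give Williamson O-alkylation there.

Step 6
Reactants: 12 1-[2,6-dihydroxy-4-(3-methylbut-2-enyloxy)phenyl]ethanone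
Product: 14 1-[2,4,6-trihydroxy-3-(2-methylbut-3-en-2-yl)phenyl]ethanone, via ortho-dienone 13 (not isolated)
Conditions: N,N-diethylaniline, 190 °C, sealed tube, Ar
Reagents that add atoms: none
Why: Aromatic Claisen rearrangement ([3,3]) of the prenyl ether delivers the inverted 2-methylbut-3-en-2-yl group to an ortho carbon; C3 and C5 are equivalent by symmetry, the para carbon carries the acetyl group, and tautomerisation of dienone 13 restores the arene.

Step 7
Reactants: 14 1-[2,4,6-trihydroxy-3-(2-methylbut-3-en-2-yl)phenyl]ethanone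
Product: 15 1-[2-hydroxy-4,6-bis(methoxymethoxy)-3-(2-methylbut-3-en-2-yl)phenyl]ethanone
Conditions: MOMCl (2.2 equiv), iPr2NEt, CH2Cl2, 0 °C to rt
Reagents that add atoms: chloromethyl methyl ether, COCCl
Why: MOM ether formation under amine base should take the free 4-OH and the less hindered chelated hydroxyl (O6), while the 2-OH, wedged between the quaternary side chain and the acetyl group and held in the hydrogen bond, stays free.

Step 8
Reactants: 15 1-[2-hydroxy-4,6-bis(methoxymethoxy)-3-(2-methylbut-3-en-2-yl)phenyl]ethanone; 9 8-(methoxymethoxy)-2,2-dimethyl-5-(3-methylbut-2-enyl)-2H-chromene-6-carbaldehyde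
Product: 17 3-hydroxy-5,7-bis(methoxymethoxy)-2-[8-(methoxymethoxy)-2,2-dimethyl-5-(3-methylbut-2-enyl)-2H-chromen-6-yl]-8-(2-methylbut-3-en-2-yl)-4H-chromen-4-one, via chalcone 16 (not isolated)
Conditions: KOH (50% aq.), EtOH, rt, 48 h; then 0 °C, 30% H2O2, 0 °C to rt
Reagents that add atoms: hydrogen peroxide, OO
Why: Claisen–Schmidt aldol condensation of the acetophenone enolate with the non-enolisable aldehyde gives the E-chalcone (E1cB dehydration, thermodynamic geometry), and alkaline hydrogen peroxide then effects Algar–Flynn–Oyamada oxidative cyclisation through the phenoxide next to the ketone to the 3-hydroxychromen-4-one, the electron-rich side-chain and chromene double bonds being inert to nucleophilic peroxide.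

Step 9
Reactants: 17 3-hydroxy-5,7-bis(methoxymethoxy)-2-[8-(methoxymethoxy)-2,2-dimethyl-5-(3-methylbut-2-enyl)-2H-chromen-6-yl]-8-(2-methylbut-3-en-2-yl)-4H-chromen-4-one
Product: 18 Broussoflavonol D
Conditions: 3 M HCl (aq.), MeOH, 45 °C
Reagents that add atoms: none
Why: Acid-catalysed acetal exchange should cleave the three MOM ethers, while the 2'-prenyl group has no ortho hydroxyl to cyclise onto and mild acid should leave the terminal vinyl group and the chromene intact.

Compound list
1 | 2-bromo-4,5-dihydroxybenzaldehyde | O=Cc1cc(O)c(O)cc1Br | starting material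
2 | 2-bromo-4-hydroxy-5-(methoxymethoxy)benzaldehyde | O=Cc1cc(OCOC)c(O)cc1Br | intermediate
3 | tributyl(3-methylbut-2-enyl)stannane | CCCC[Sn](CCCC)(CCCC)CC=C(C)C | starting material
4 | 4-hydroxy-5-(methoxymethoxy)-2-(3-methylbut-2-enyl)benzaldehyde | O=Cc1cc(OCOC)c(O)cc1CC=C(C)C | intermediate
5 | 4-hydroxy-5-(methoxymethoxy)-2-(3-methylbut-2-enyl)benzene-1,3-dicarbaldehyde | O=Cc1cc(OCOC)c(O)c(C=O)c1CC=C(C)C | intermediate
6 | (2-methylprop-1-enyl)boronic acid | CC(C)=CB(O)O | starting material
7 | racemic 3-[1-(dibenzylamino)-3-methylbut-2-enyl]-4-hydroxy-5-(methoxymethoxy)-2-(3-methylbut-2-enyl)benzaldehyde | O=Cc1cc(OCOC)c(O)c(C(C=C(C)C)N(Cc2ccccc2)Cc2ccccc2)c1CC=C(C)C | intermediate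
8 | 5-(methoxymethoxy)-2-(3-methylbut-2-enyl)-3-(3-methylbut-2-enylidene)-4-oxocyclohexa-1,5-diene-1-carbaldehyde | O=CC1=C(CC=C(C)C)C(=CC=C(C)C)C(=O)C(OCOC)=C1 | intermediate
9 | 8-(methoxymethoxy)-2,2-dimethyl-5-(3-methylbut-2-enyl)-2H-chromene-6-carbaldehyde | O=Cc1cc(OCOC)c2c(c1CC=C(C)C)C=CC(C)(C)O2 | intermediate
10 | 1-(2,4,6-trihydroxyphenyl)ethanone | CC(=O)c1c(O)cc(O)cc1O | starting material
11 | 1-bromo-3-methylbut-2-ene | CC(C)=CCBr | starting material
12 | 1-[2,6-dihydroxy-4-(3-methylbut-2-enyloxy)phenyl]ethanone | CC(=O)c1c(O)cc(OCC=C(C)C)cc1O | intermediate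
13 | racemic 4-acetyl-3,5-dihydroxy-6-(2-methylbut-3-en-2-yl)cyclohexa-2,4-dien-1-one | CC(=O)C1=C(O)C(C(C)(C)C=C)C(=O)C=C1O | intermediate
14 | 1-[2,4,6-trihydroxy-3-(2-methylbut-3-en-2-yl)phenyl]ethanone | CC(=O)c1c(O)cc(O)c(C(C)(C)C=C)c1O | intermediate
15 | 1-[2-hydroxy-4,6-bis(methoxymethoxy)-3-(2-methylbut-3-en-2-yl)phenyl]ethanone | CC(=O)c1c(OCOC)cc(OCOC)c(C(C)(C)C=C)c1O | intermediate
16 | (E)-1-[2-hydroxy-4,6-bis(methoxymethoxy)-3-(2-methylbut-3-en-2-yl)phenyl]-3-[8-(methoxymethoxy)-2,2-dimethyl-5-(3-methylbut-2-enyl)-2H-chromen-6-yl]prop-2-en-1-one | COCOc1cc(OCOC)c(C(C)(C)C=C)c(O)c1C(=O)/C=C/c1cc(OCOC)c2c(c1CC=C(C)C)C=CC(C)(C)O2 | intermediate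
17 | 3-hydroxy-5,7-bis(methoxymethoxy)-2-[8-(methoxymethoxy)-2,2-dimethyl-5-(3-methylbut-2-enyl)-2H-chromen-6-yl]-8-(2-methylbut-3-en-2-yl)-4H-chromen-4-one | C=CC(C)(C)c1c(OCOC)cc(OCOC)c2c(=O)c(O)c(-c3cc(OCOC)c4c(c3CC=C(C)C)C=CC(C)(C)O4)oc12 | intermediate
18 | Broussoflavonol D | C=CC(C)(C)c1c(O)cc(O)c2c(=O)c(O)c(-c3cc(O)c4c(c3CC=C(C)C)C=CC(C)(C)O4)oc12 | target

Total step count: 9. Longest linear sequence: 6 steps (steps 1, 2, 3, 4, 8, 9); the ring A branch (steps 5, 6, 7) joins at step 8.

Steps most likely to fail

Step 3. The phenol is deactivated by the para-formyl group and its only free ortho carbon is flanked by the prenyl chain, so formaldehyde delivery may be slow and the existing formyl group may be consumed by hydride transfer. The fallback sets out from 4 and comes back at 5: ortho-iodination with I2 and morpholine in MeOH should give 4-hydroxy-3-iodo-5-(methoxymethoxy)-2-(3-methylbut-2-enyl)benzaldehyde F1, and reductive carbonylation of the aryl iodide (Pd(PPh3)4, CO 1 atm, Bu3SnH, THF, 50 °C) should then give dialdehyde 5.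

Step 4. Alkenyl transfer to a crowded, electron-poor salicylaldehyde may stall at the iminium stage or at amine 7, and protodeboronation of the boronic acid may outrun it. The fallback sets out from 4 and comes back at 9, so it also bypasses step 3: O-alkylation of the phenol with 3-chloro-3-methylbut-1-yne (DBU, CuCl2 cat., MeCN, 0 °C) should give 5-(methoxymethoxy)-4-(2-methylbut-3-yn-2-yloxy)-2-(3-methylbut-2-enyl)benzaldehyde F2. Heating F2 in N,N-diethylaniline (180 °C) should then give chromene 9 by propargyl Claisen rearrangement to C3' (the only free ortho carbon), 1,5-hydrogen shift and oxa-6π closure.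

Step 8. Ring closure of the chalcone at the α-carbon (five-membered, aurone-type closure, favoured by the oxygen substituent flanking the ketone) may compete with the six-membered closure, and the hindered condensation may be incomplete when the peroxide is added. The fallback sets out from chalcone 16, isolated by running the condensation of 15 and 9 without the peroxide stage, and comes back at 17. Oxidative cyclisation with catalytic I2 in DMSO (110 °C) should give 5,7-bis(methoxymethoxy)-2-[8-(methoxymethoxy)-2,2-dimethyl-5-(3-methylbut-2-enyl)-2H-chromen-6-yl]-8-(2-methylbut-3-en-2-yl)-4H-chromen-4-one F3. Deprotonation at C3 with LDA (THF, −78 °C) and trapping with B(OMe)3 should give the dimethyl [5,7-bis(methoxymethoxy)-2-[8-(methoxymethoxy)-2,2-dimethyl-5-(3-methylbut-2-enyl)-2H-chromen-6-yl]-8-(2-methylbut-3-en-2-yl)-4-oxo-4H-chromen-3-yl]boronate F4. Oxidation of F4 with H2O2 and aq. NaHCO3 (THF, 0 °C) should give 17.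

Further compounds
F1 | step 3 | 4-hydroxy-3-iodo-5-(methoxymethoxy)-2-(3-methylbut-2-enyl)benzaldehyde | O=Cc1cc(OCOC)c(O)c(I)c1CC=C(C)C
F2 | step 4 | 5-(methoxymethoxy)-4-(2-methylbut-3-yn-2-yloxy)-2-(3-methylbut-2-enyl)benzaldehyde | O=Cc1cc(OCOC)c(OC(C)(C)C#C)cc1CC=C(C)C
F3 | step 8 | 5,7-bis(methoxymethoxy)-2-[8-(methoxymethoxy)-2,2-dimethyl-5-(3-methylbut-2-enyl)-2H-chromen-6-yl]-8-(2-methylbut-3-en-2-yl)-4H-chromen-4-one | C=CC(C)(C)c1c(OCOC)cc(OCOC)c2c(=O)cc(-c3cc(OCOC)c4c(c3CC=C(C)C)C=CC(C)(C)O4)oc12
F4 | step 8 | dimethyl [5,7-bis(methoxymethoxy)-2-[8-(methoxymethoxy)-2,2-dimethyl-5-(3-methylbut-2-enyl)-2H-chromen-6-yl]-8-(2-methylbut-3-en-2-yl)-4-oxo-4H-chromen-3-yl]boronate | C=CC(C)(C)c1c(OCOC)cc(OCOC)c2c(=O)c(B(OC)OC)c(-c3cc(OCOC)c4c(c3CC=C(C)C)C=CC(C)(C)O4)oc12
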